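**Retrosynthetic overview**
1. Target ⇐ C4 silyl ether ⇐ eleven-membered ring closed last by Ni/Cr (Nozaki–Hiyama–Kishi) addition of a C8 alkenyl triflate to the C7 aldehyde.
2. Alkenyl triflate and C1=CH2 ⇐ one fluoride-triggered fragmentation/triflation of a silylmethyl cyclobutyl ketone; the cyclobutane masks both target alkenes while the carvone isopropenyl group is converted into the C15 acetate (Criegee) and C16 is oxygenated.
3. Cyclobutane (C10–C11 bond, cyclopentane ring) ⇐ intramolecular enone–allylsilane [2+2] photocycloaddition of a 4,4-disubstituted enone made from (S)-carvone by two alkylations and a Wharton transposition.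
4. Side chain (C1–C7, C11–C13) ⇐ cross-metathesis, Bunnelle allylsilane synthesis and chelation-controlled homoenolate addition to the aldehyde from the (R)-Roche ester.
5. Ring order: six-membered ring (bought) → cyclopentane plus temporary cyclobutane (photochemical) → cyclobutane opened → eleven-membered ring.

Locants used below: C1–C16 are the ring carbons of the target in the order of its SMILES (C1 carries the exocyclic CH2; C4 and C7 are the carbinols; C8=C9 is the ring alkene; C10 and C14 are the ring-fusion carbons; C15 and C16 carry the acetates).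

**Route**

Step 1
Reactants: 1 methyl (R)-3-hydroxy-2-methylpropanoate (Roche ester)
Product: 2 methyl (R)-3-(benzyloxy)-2-methylpropanoate
Conditions: BnOC(=NH)CCl3, TfOH (cat.), CH2Cl2/cyclohexane, 0 °C to rt
Reagents that add atoms: benzyl 2,2,2-trichloroacetimidate, ClC(Cl)(Cl)C(=N)OCc1ccccc1
Why: Acid-catalysed trichloroacetimidate O-benzylation installs the chelating ether without touching the base-sensitive α-stereocentre (future C5).

Step 2
Reactants: 2 methyl (R)-3-(benzyloxy)-2-methylpropanoate
Product: 3 (R)-3-(benzyloxy)-2-methylpropanal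
Conditions: iBu2AlH, CH2Cl2, −78 °C
Reagents that add atoms: none
Why: Low-temperature partial ester reduction stops at the aluminium hemiacetal and gives the aldehyde, which is used crude so that C5 does not epimerise.

Step 3
Reactants: 3 (R)-3-(benzyloxy)-2-methylpropanal
Product: 5 lactone (5S)-5-[(2R)-1-(benzyloxy)propan-2-yl]oxolan-2-one, via hydroxy ester 4 (not isolated)
Conditions: [(1-ethoxycyclopropyl)oxy]trimethylsilane, TiCl4, CH2Cl2, 0 °C to rt; then 3, 0 °C; then TsOH (cat.), toluene, 60 °C
Reagents that add atoms: [(1-ethoxycyclopropyl)oxy]trimethylsilane, CCOC1(CC1)O[Si](C)(C)C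
Why: Nakamura–Kuwajima titanium homoenolate addition under Cram-chelate control (the RTiCl3 centre binds the aldehyde and benzyloxy oxygens and delivers carbon anti to the C5 methyl) lets the bought C5 centre set C4 (4S, anti), and the hydroxy ester then lactonises.

Step 4
Reactants: 5 lactone benzyl ether
Product: 6 (5S)-5-[(2R)-1-hydroxypropan-2-yl]oxolan-2-one
Conditions: H2 (1 atm), Pd/C, EtOAc, rt
Reagents that add atoms: none
Why: Catalytic hydrogenolysis removes the benzyl ether; the lactone and both stereocentres are inert.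

Step 5
Reactants: 6 hydroxy lactone
Product: 8 enol ether (5S)-5-[(2R)-4-methoxybut-3-en-2-yl]oxolan-2-one (E/Z mixture), via aldehyde 7 (not isolated)
Conditions: Dess–Martin periodinane, CH2Cl2, rt; then Ph3P=CHOMe [from (methoxymethyl)triphenylphosphonium chloride and KN(SiMe3)2], THF, −78 to 0 °C
Reagents that add atoms: (methoxymethyl)triphenylphosphonium chloride, [Cl-].COC[P+](c1ccccc1)(c1ccccc1)c1ccccc1
Why: Dess–Martin oxidation followed at once by Wittig methoxymethylenation adds C7; the β-acyloxy α-methyl aldehyde is never stored, so C5 is not epimerised (the same aldehyde type as the Prelog–Djerassi lactone aldehyde).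

Step 6
Reactants: 8 enol ether
Product: 9 (5S)-5-[(2R)-4,4-dimethoxybutan-2-yl]oxolan-2-one
Conditions: MeOH, PPTS (cat.), rt
Reagents that add atoms: methanol, CO
Why: Acid-catalysed addition of methanol to the enol ether (acetalisation) masks C7 as a dimethyl acetal that survives base, hydrazine, ozone and fluoride.

Step 7
Reactants: 9 acetal lactone
Product: 11 allylsilane alcohol (5S,6R)-8,8-dimethoxy-6-methyl-2-[(trimethylsilyl)methyl]oct-1-en-5-ol, via diol 10 (not isolated)
Conditions: Me3SiCH2MgCl, CeCl3, THF, −78 °C to rt; then SiO2, CH2Cl2, rt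
Reagents that add atoms: (trimethylsilyl)methylmagnesium chloride, C[Si](C)(C)C[Mg]Cl
Why: Bunnelle–Narayanan allylsilane synthesis: double addition of the organocerium reagent to the lactone carbonyl (C1), then Peterson elimination of the tertiary β-silyl carbinol on silica; no stereocentre is involved.

Step 8
Reactants: 11 allylsilane alcohol
Product: 12 tert-butyldimethylsilyl ether of 11
Conditions: tBuMe2SiCl, imidazole, DMF, rt
Reagents that add atoms: tert-butyl(chloro)dimethylsilane, CC(C)(C)[Si](C)(C)Cl
Why: Standard silylation protects the C4 hydroxyl against the later enolate, oxidation and acetylation steps.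

Step 9
Reactants: 12 silyl ether
Product: 13 iodide tert-butyl{[(3R,4S)-10-iodo-1,1-dimethoxy-3-methyl-7-[(trimethylsilyl)methyl]dec-7-en-4-yl]oxy}dimethylsilane (E/Z mixture)
Conditions: 4-iodobut-1-ene (4 equiv), second-generation Hoveyda–Grubbs catalyst (5 mol %), CH2Cl2, 40 °C
Reagents that add atoms: 4-iodobut-1-ene, C=CCCI
Why: Olefin cross-metathesis of the 1,1-disubstituted allylsilane with an excess of the terminal alkene gives the trisubstituted allylsilane; its E/Z ratio is irrelevant because the alkene is consumed in step 15.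

Step 10
Reactants: 14 (S)-(+)-carvone
Product: 15 6-methylcarvone (5S,6R)-2,6-dimethyl-5-(prop-1-en-2-yl)cyclohex-2-en-1-one (trans epimer major)
Conditions: LiN(iPr)2, THF, −78 °C; then MeI, −78 to 0 °C
Reagents that add atoms: iodomethane, CI
Why: Kinetic α'-deprotonation and enolate methylation; the configuration at the new centre is irrelevant because it is enolised again in step 11.

Step 11
Reactants: 15 6-methylcarvone; 13 iodide
Product: 16 6-alkyl-6-methylcarvone (C14 quaternary; methyl cis and side chain trans to the isopropenyl group)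
Conditions: LiN(iPr)2, THF, −78 °C; then 13, DMPU, −78 to 0 °C
Reagents that add atoms: none
Why: SN2 alkylation of the cross-conjugated lithium enolate; the iodide approaches anti to the neighbouring isopropenyl group, so the bought carvone centre sets the C14 quaternary centre.

Step 12
Reactants: 16 dialkylated carvone
Product: 17 C8–C9 epoxy ketone (oxygen anti to the isopropenyl group)
Conditions: H2O2 (30 % aq.), NaOH, MeOH, 0 °C
Reagents that add atoms: hydrogen peroxide, OO
Why: Weitz–Scheffer nucleophilic epoxidation attacks only the enone (allylsilane and isopropenyl are untouched); the epoxide configuration is erased in step 14.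

Step 13
Reactants: 17 epoxy ketone
Product: 18 transposed allylic alcohol (C8 hydroxyl, C9=C10 alkene)
Conditions: N2H4·H2O, AcOH (cat.), MeOH, 0 °C to rt
Reagents that add atoms: none
Why: Wharton transposition: the epoxy hydrazone opens to a vinyl diazene that loses N2, moving the oxygen from C10 to C8.

Step 14
Reactants: 18 allylic alcohol
Product: 19 transposed enone (C8 ketone, C9=C10, C14 quaternary at the γ-position)
Conditions: MnO2, CH2Cl2, rt
Reagents that add atoms: none
Why: MnO2 oxidises only the allylic alcohol and gives the 4,4-disubstituted 2-methylcyclohexenone chromophore.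

Step 15
Reactants: 19 enone
Product: 20 tricyclic photoadduct (cyclobutane C9–C10–C11–C1; C10-H, C11-H and C14-methyl cis; epimers at C1)
Conditions: hν (350 nm, Pyrex), degassed cyclohexane (0.01 M), rt
Reagents that add atoms: none
Why: Intramolecular enone–alkene [2+2] photocycloaddition: the triplet enone bonds C10 to C11 first (five-membered ring, rule of five) from the face of the C14 tether and the biradical then closes C9–C1, so the cis-fused cyclobutane fixes C10 and C11 relative to C14, and the three-atom tether reacts much faster than the isopropenyl group.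

Step 16
Reactants: 20 photoadduct
Product: 21 C16 α-hydroxy ketone (hydroxyl trans to the isopropenyl group)
Conditions: KN(SiMe3)2, THF, −78 °C; then 2-(benzenesulfonyl)-3-phenyloxaziridine, −78 °C
Reagents that add atoms: 2-(benzenesulfonyl)-3-phenyloxaziridine, O=S(=O)(c1ccccc1)N1OC1c1ccccc1
Why: Davis enolate hydroxylation; C9 is quaternary, so only the C16 enolate can form, and the racemic oxaziridine approaches anti to the vicinal isopropenyl group (sets C16).

Step 17
Reactants: 21 hydroxy ketone
Product: 23 C15,C16 trans-diacetate, via methoxy hydroperoxide 22 (not isolated)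
Conditions: O3, CH2Cl2/MeOH, −78 °C; then Ac2O, Et3N, DMAP (cat.), CH2Cl2, 0 °C to rt
Reagents that add atoms: ozone, [O-][O+]=O; methanol, CO; acetic anhydride, CC(=O)OC(C)=O
Why: Ozonolysis in methanol then Criegee rearrangement of the peracetate moves C15 from carbon to oxygen with retention, so the carvone stereocentre becomes the C15 acetate, while the C16 hydroxyl is acetylated in the same pot and the cyclobutane keeps both future alkenes away from ozone.

Step 18
Reactants: 23 diacetate cyclobutyl ketone
Product: 24 C8 alkenyl triflate with C1 exocyclic methylene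
Conditions: CsF, PhNTf2, DME, 0 °C to rt
Reagents that add atoms: N-phenylbis(trifluoromethanesulfonimide), O=S(=O)(N(c1ccccc1)S(=O)(=O)C(F)(F)F)C(F)(F)F
Why: Proposed new method: fluoride attack on silicon lets the C–Si σ bond push into the strained C1–C9 cyclobutane bond that is aligned with the C8 carbonyl (Grob-type retro-carbosilylation), releasing the C1=CH2 alkene and a C8–C9 caesium enolate of defined regiochemistry that PhNTf2 traps as the tetrasubstituted enol triflate; the closest known reactions are the Lewis-acid silicon-terminated opening of (silylmethyl)cyclobutyl ketones, the De Mayo retro-aldol opening of enone photoadducts and enolate O-triflation with PhNTf2.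

Step 19
Reactants: 24 alkenyl triflate
Product: 25 C7 aldehyde
Conditions: PPTS (cat.), acetone/H2O (9:1), 45 °C
Reagents that add atoms: water, O
Why: Mild acid-catalysed acetal hydrolysis frees the aldehyde and leaves the secondary silyl ether, the acetates and the triflate intact.

Step 20
Reactants: 25 aldehyde triflate
Product: 26 macrocyclic allylic alcohol (7S; C4 silyl ether)
Conditions: CrCl2 (10 equiv), NiCl2 (cat.), DMSO/THF (0.002 M), rt
Reagents that add atoms: none
Why: Nozaki–Hiyama–Kishi coupling at high dilution: nickel (reduced in situ to its zerovalent state) inserts into the alkenyl triflate, transmetalation gives the alkenyl species of trivalent chromium, and this adds to the C7 aldehyde to close the eleven-membered ring, attacking the aldehyde face turned away from the C16 acetate (substrate control of C7).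

Step 21
Reactants: 26 silyl ether
Product: 27 target CNP0114864.2
Conditions: HF·pyridine, pyridine, THF, 0 °C to rt
Reagents that add atoms: none
Why: Buffered fluoride desilylation frees the C4 hydroxyl without acetate cleavage or migration.

**Compound list**
1 | methyl (R)-3-hydroxy-2-methylpropanoate | COC(=O)[C@H](C)CO | starting material
2 | methyl (R)-3-(benzyloxy)-2-methylpropanoate | COC(=O)[C@H](C)COCc1ccccc1 | intermediate
3 | (R)-3-(benzyloxy)-2-methylpropanal | O=C[C@H](C)COCc1ccccc1 | intermediate
4 | ethyl (4S,5R)-6-(benzyloxy)-4-hydroxy-5-methylhexanoate | CCOC(=O)CC[C@H](O)[C@H](C)COCc1ccccc1 | intermediate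
5 | (5S)-5-[(2R)-1-(benzyloxy)propan-2-yl]oxolan-2-one | O=C1CC[C@H](O1)[C@H](C)COCc1ccccc1 | intermediate
6 | (5S)-5-[(2R)-1-hydroxypropan-2-yl]oxolan-2-one | O=C1CC[C@H](O1)[C@H](C)CO | intermediate
7 | (2S)-2-[(2S)-5-oxooxolan-2-yl]propanal | O=C1CC[C@H](O1)[C@H](C)C=O | intermediate
8 | (5S)-5-[(2R)-4-methoxybut-3-en-2-yl]oxolan-2-one, E/Z mixture | O=C1CC[C@H](O1)[C@H](C)C=COC | intermediate
9 | (5S)-5-[(2R)-4,4-dimethoxybutan-2-yl]oxolan-2-one | O=C1CC[C@H](O1)[C@H](C)CC(OC)OC | intermediate
10 | (5S,6R)-8,8-dimethoxy-6-methyl-1-(trimethylsilyl)-2-[(trimethylsilyl)methyl]octane-2,5-diol | C[Si](C)(C)CC(O)(C[Si](C)(C)C)CC[C@H](O)[C@H](C)CC(OC)OC | intermediate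
11 | (5S,6R)-8,8-dimethoxy-6-methyl-2-[(trimethylsilyl)methyl]oct-1-en-5-ol | C=C(C[Si](C)(C)C)CC[C@H](O)[C@H](C)CC(OC)OC | intermediate
12 | tert-butyldimethylsilyl ether of 11 | C=C(C[Si](C)(C)C)CC[C@H](O[Si](C)(C)C(C)(C)C)[C@H](C)CC(OC)OC | intermediate
13 | side-chain iodide, (3R,4S), E/Z mixture at the trisubstituted alkene | ICCC=C(C[Si](C)(C)C)CC[C@H](O[Si](C)(C)C(C)(C)C)[C@H](C)CC(OC)OC | intermediate
14 | (S)-(+)-carvone | C1=C(C)C(=O)C[C@@H](C(C)=C)C1 | starting material
15 | (5S,6R)-6-methylcarvone (trans; used with its C6 epimer) | C1=C(C)C(=O)[C@H](C)[C@@H](C(C)=C)C1 | intermediate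
16 | 6-alkyl-6-methylcarvone, methyl cis and chain trans to isopropenyl | C1=C(C)C(=O)[C@](C)(CCC=C(C[Si](C)(C)C)CC[C@H](O[Si](C)(C)C(C)(C)C)[C@H](C)CC(OC)OC)[C@@H](C(C)=C)C1 | intermediate
17 | C8–C9 epoxy ketone, oxygen anti to isopropenyl | [C@@H]1(O2)[C@@]2(C)C(=O)[C@](C)(CCC=C(C[Si](C)(C)C)CC[C@H](O[Si](C)(C)C(C)(C)C)[C@H](C)CC(OC)OC)[C@@H](C(C)=C)C1 | intermediate
18 | transposed allylic alcohol (C8-OH, C9=C10) | O[C@@H]1C(C)=C[C@](C)(CCC=C(C[Si](C)(C)C)CC[C@H](O[Si](C)(C)C(C)(C)C)[C@H](C)CC(OC)OC)[C@@H](C(C)=C)C1 | intermediate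
19 | transposed enone (C8=O, C9=C10) | O=C1C(C)=C[C@](C)(CCC=C(C[Si](C)(C)C)CC[C@H](O[Si](C)(C)C(C)(C)C)[C@H](C)CC(OC)OC)[C@@H](C(C)=C)C1 | intermediate
20 | tricyclic photoadduct, C1 epimers | O=C1[C@@]2(C)[C@@H]3[C@@H](CC[C@]3(C)[C@@H](C(C)=C)C1)C2(C[Si](C)(C)C)CC[C@H](O[Si](C)(C)C(C)(C)C)[C@H](C)CC(OC)OC | intermediate
21 | C16 α-hydroxy ketone | O=C1[C@@]2(C)[C@@H]3[C@@H](CC[C@]3(C)[C@@H](C(C)=C)[C@@H]1O)C2(C[Si](C)(C)C)CC[C@H](O[Si](C)(C)C(C)(C)C)[C@H](C)CC(OC)OC | intermediate
22 | C15 2-hydroperoxy-2-methoxypropan-2-yl intermediate | O=C1[C@@]2(C)[C@@H]3[C@@H](CC[C@]3(C)[C@@H](C(C)(OC)OO)[C@@H]1O)C2(C[Si](C)(C)C)CC[C@H](O[Si](C)(C)C(C)(C)C)[C@H](C)CC(OC)OC | intermediate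
23 | C15,C16 trans-diacetate cyclobutyl ketone | O=C1[C@@]2(C)[C@@H]3[C@@H](CC[C@]3(C)[C@@H](OC(C)=O)[C@@H]1OC(C)=O)C2(C[Si](C)(C)C)CC[C@H](O[Si](C)(C)C(C)(C)C)[C@H](C)CC(OC)OC | intermediate
24 | C8 alkenyl triflate, C1=CH2, C7 dimethyl acetal | C=C(CC[C@H](O[Si](C)(C)C(C)(C)C)[C@H](C)CC(OC)OC)[C@@H]1CC[C@@]2(C)[C@@H]1C(C)=C(OS(=O)(=O)C(F)(F)F)[C@@H](OC(C)=O)[C@@H]2OC(C)=O | intermediate
25 | C7 aldehyde alkenyl triflate | C=C(CC[C@H](O[Si](C)(C)C(C)(C)C)[C@H](C)CC=O)[C@@H]1CC[C@@]2(C)[C@@H]1C(C)=C(OS(=O)(=O)C(F)(F)F)[C@@H](OC(C)=O)[C@@H]2OC(C)=O | intermediate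
26 | macrocycle, (7S)-alcohol, C4 silyl ether | C=C1CC[C@H](O[Si](C)(C)C(C)(C)C)[C@H](C)C[C@H](O)C2=C(C)[C@@H]3[C@H]1CC[C@]3(C)[C@@H](OC(C)=O)[C@@H]2OC(C)=O | intermediate
27 | CNP0114864.2 | C=C1CC[C@H](O)[C@H](C)C[C@H](O)C2=C(C)[C@@H]3[C@H]1CC[C@]3(C)[C@@H](OC(C)=O)[C@@H]2OC(C)=O | target

**Totals and weak points**
Total steps: 21. Longest linear sequence: 20 (steps 1–9, then 11–21).

Step 18 (the proposed new fragmentation–triflation) is the least certain step: fluoride may fail to trigger the C–C cleavage, or the enolate may be lost before it is sulfonylated. The fallback separates cleavage and triflation along established lines. Setting out from 23, catalytic Me3SiOTf (5 mol %, CH2Cl2, −78 °C, 0.005 M) brings about the Lewis-acid-triggered, silicon-terminated opening that (silylmethyl)cyclobutyl ketones are known to undergo, with silicon ending on oxygen, to give the ring-opened trimethylsilyl enol ether F1. F1 is then converted into the triflate by the standard CsF/PhNTf2 procedure for silyl enol ethers, which brings the route back at 24. The dimethyl acetal is the group at risk in this detour, hence the low temperature and high dilution.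

Step 20 (Ni/Cr ring closure) may give the eleven-membered ring with poor control at C7. The fallback decouples ring closure from C7 control. Setting out from 25, the ring is closed as before without regard to selectivity, and the mixture of 26 and its C7 epimer F2 is oxidised with Dess–Martin periodinane to the macrocyclic enone F3. F3 is reduced under Luche conditions (NaBH4, CeCl3·7H2O, MeOH, −78 °C), hydride adding from the outer face of the ring, and the route is rejoined at 26.

Step 13 (Wharton transposition) can be low-yielding on this hindered epoxy ketone with a neighbouring quaternary carbon. The fallback avoids the epoxide. Setting out from 16, Luche reduction (NaBH4, CeCl3·7H2O, MeOH, −78 °C) gives the C10 allylic alcohol F4. Catalytic Ph3SiOReO3 (Et2O, 0 °C) then effects the known 1,3-transposition of the allylic alcohol toward the less hindered C8 position, rejoining the route at 18; either C8 epimer serves because step 14 removes that centre.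

**Further compounds**
F1 | step 18 | ring-opened trimethylsilyl enol ether (C8 OSiMe3, C8=C9, C1=CH2, otherwise as 24) | C=C(CC[C@H](O[Si](C)(C)C(C)(C)C)[C@H](C)CC(OC)OC)[C@@H]1CC[C@@]2(C)[C@@H]1C(C)=C(O[Si](C)(C)C)[C@@H](OC(C)=O)[C@@H]2OC(C)=O
F2 | step 20 | C7 epimer of 26 | C=C1CC[C@H](O[Si](C)(C)C(C)(C)C)[C@H](C)C[C@@H](O)C2=C(C)[C@@H]3[C@H]1CC[C@]3(C)[C@@H](OC(C)=O)[C@@H]2OC(C)=O
F3 | step 20 | macrocyclic C7 enone | C=C1CC[C@H](O[Si](C)(C)C(C)(C)C)[C@H](C)CC(=O)C2=C(C)[C@@H]3[C@H]1CC[C@]3(C)[C@@H](OC(C)=O)[C@@H]2OC(C)=O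
F4 | step 13 | C10 allylic alcohol from 1,2-reduction of 16 (C10 epimers) | C1=C(C)C(O)[C@](C)(CCC=C(C[Si](C)(C)C)CC[C@H](O[Si](C)(C)C(C)(C)C)[C@H](C)CC(OC)OC)[C@@H](C(C)=C)C1
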